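The route rests on cutting the C2–C1' bond between ring C and ring B. C2 is the β-carbon of the C4 ketone and C3, which carries the methoxyl, is its enolisable α-carbon, so an aryl–rhodium species from a ring B boronic acid can add in conjugate fashion to a flat, achiral 3-methoxychromone. In one operation the ligand on rhodium fixes C2 and protonation of the enolate under equilibrating conditions delivers the trans-diequatorial C3, completing the skeleton. The precursor is a 3,7-dimethoxychromone whose 5- and 6-oxygens are tied up as a diphenylmethylene ketal; the partner is 3-benzyloxy-4-methoxyphenylboronic acid. One hydrogenolysis then frees all three phenols.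

Key step: step 5

Remark: 2,6-dimethoxybenzene-1,4-diol is taken as a catalogue compound; it and the two hydroquinones made from it (3 and 4) are air-sensitive and are handled under argon.
Remark: the diene antipode written in step 5 is assumed to give 2R. Because the 3-methoxyl reverses the CIP order at C2, this is the facial sense that gives (2S)-flavanones from 3-unsubstituted chromones. The sense is to be confirmed on a trial run by circular dichroism against known (2R,3R)-dihydroflavonols, and the mirror-image ligand is used if it proves opposite.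

Step 1
Reactants: 1 2,6-dimethoxybenzene-1,4-diol; 2 methoxyacetic acid
Product: 3 1-(3,6-dihydroxy-2,4-dimethoxyphenyl)-2-methoxyethan-1-one
Conditions: BF3·OEt2 (as solvent), 80–90 °C, Ar; aq NaOAc work-up
Reagents that add atoms: none
Why: Friedel–Crafts C-acylation (directly or through O-acylation and Fries shift) under BF3 activation should occur at either of the two symmetry-equivalent free ring positions, each ortho to a hydroxyl, and stop after one acylation because the chelated aryl ketone deactivates the ring.

Step 2
Reactants: 3 1-(3,6-dihydroxy-2,4-dimethoxyphenyl)-2-methoxyethan-1-one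
Product: 4 2-methoxy-1-(2,3,6-trihydroxy-4-methoxyphenyl)ethan-1-one
Conditions: BCl3 (3 equiv), CH2Cl2, −78 to 0 °C, Ar; then H2O
Reagents that add atoms: none
Why: Chelation-directed Lewis-acid ether cleavage should remove only the methyl of the methoxyl ortho to the ketone, whose oxygen is twisted out of conjugation and leaves as a vinylogous carboxylate when chloride attacks the methyl group, while the para methoxyl and the aliphatic methoxyl react much more slowly in the cold.

Step 3
Reactants: 4 2-methoxy-1-(2,3,6-trihydroxy-4-methoxyphenyl)ethan-1-one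
Product: 5 1-(5-hydroxy-7-methoxy-2,2-diphenyl-1,3-benzodioxol-4-yl)-2-methoxyethan-1-one
Conditions: Ph2CCl2 (1.3 equiv), Ph2O, 170 °C, Ar
Reagents that add atoms: dichlorodiphenylmethane, ClC(Cl)(c1ccccc1)c1ccccc1
Why: Catechol ketalisation by double substitution of the benzylic gem-dichloride can close a five-membered dioxole only across the one vicinal pair of hydroxyls, so the hydroxyl hydrogen-bonded to the ketone stays free, and the base-free medium avoids air oxidation of the para-dihydroxy arene.

Step 4
Reactants: 5 1-(5-hydroxy-7-methoxy-2,2-diphenyl-1,3-benzodioxol-4-yl)-2-methoxyethan-1-one; 6 N,N-dimethylformamide dimethyl acetal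
Product: 8 3,7-dimethoxy-5,6-(diphenylmethylenedioxy)-4H-chromen-4-one, via enaminone 7 (not isolated)
Conditions: toluene, 100 °C; then AcOH, rt to 50 °C
Reagents that add atoms: none
Why: Condensation of the activated α-methoxy methylene with the amide acetal gives the enaminone, and addition of the ortho phenol to its β-carbon followed by loss of dimethylamine (the enaminone route to chromones and isoflavones) closes the pyranone through the O1–C2 bond.

Step 5
Reactants: 8 3,7-dimethoxy-5,6-(diphenylmethylenedioxy)-4H-chromen-4-one; 9 3-benzyloxy-4-methoxyphenylboronic acid (2 equiv)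
Product: 11 (2R,3R)-2-(3-benzyloxy-4-methoxyphenyl)-3,7-dimethoxy-5,6-(diphenylmethylenedioxy)chroman-4-one, via cis epimer 10 (not isolated)
Conditions: [RhCl(C2H4)2]2 (2.5 mol%, monovalent rhodium), (S,S)-2,5-diphenylbicyclo[2.2.2]octa-2,5-diene (5.5 mol%), KOH (0.2 equiv), dioxane/H2O, 50 °C; then Et3N, rt
Reagents that add atoms: none
Why: A rhodium hydroxide carrying the chiral diene transmetalates with the boronic acid, the aryl–rhodium species inserts the C2=C3 bond of the chromone with the aryl delivered to the unsubstituted C2 (the β-carbon of the C4 ketone), and hydrolysis of the oxa-allyl rhodium enolate puts hydrogen on C3 and returns the hydroxide. The closest known reaction type is the Hayashi–Miyaura enantioselective 1,4-addition of arylboronic acids to chromones, which gives flavanones with rhodium–diene or rhodium–bisphosphine catalysts; the 3-methoxyl is an extra α-substituent on an established acceptor class. No ring is closed, because ring B is joined through the C2–C1' bond to the preformed ring A/ring C bicycle. C2 (R) is controlled by the ligand, which distinguishes the two faces of the flat, achiral chromone, and C3 (R) by thermodynamics, since protonation and amine-mediated enolisation converge the cis epimer 10 onto the trans isomer with aryl and methoxyl both equatorial. The step needs face selectivity, 1,4- over 1,2-addition, trans selectivity and survival of the pyranone; these are secured by the hydrogen-only C2, the absence of free phenols, the capped 5-oxygen, the 4'-methoxyl (no 4'-phenoxide to drive a retro-oxa-Michael opening) and hydroxide that is buffered as the boronate.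

Step 6
Reactants: 11 (2R,3R)-2-(3-benzyloxy-4-methoxyphenyl)-3,7-dimethoxy-5,6-(diphenylmethylenedioxy)chroman-4-one
Product: 12 (2R,3R)-5,6-dihydroxy-2-(3-hydroxy-4-methoxyphenyl)-3,7-dimethoxychroman-4-one
Conditions: H2 (1 atm), Pd/C (10 wt% Pd), THF/MeOH, rt
Reagents that add atoms: none
Why: Catalytic hydrogenolysis should cleave the benzylic C–O bonds of the benzyl ether and of the diphenylmethylene ketal in one neutral operation, leaving the C2 and C3 stereocentres, the chelated aryl ketone and the methyl ethers untouched when it is stopped at the calculated hydrogen uptake.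

Compound list
1 | 2,6-dimethoxybenzene-1,4-diol | COc1cc(O)cc(OC)c1O | starting material
2 | methoxyacetic acid | COCC(=O)O | starting material
3 | 1-(3,6-dihydroxy-2,4-dimethoxyphenyl)-2-methoxyethan-1-one | COCC(=O)c1c(O)cc(OC)c(O)c1OC | intermediate
4 | 2-methoxy-1-(2,3,6-trihydroxy-4-methoxyphenyl)ethan-1-one | COCC(=O)c1c(O)cc(OC)c(O)c1O | intermediate
5 | 1-(5-hydroxy-7-methoxy-2,2-diphenyl-1,3-benzodioxol-4-yl)-2-methoxyethan-1-one | COCC(=O)c1c(O)cc(OC)c2OC(c3ccccc3)(c3ccccc3)Oc12 | intermediate
6 | N,N-dimethylformamide dimethyl acetal | COC(OC)N(C)C | starting material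
7 | (Z)-3-(dimethylamino)-1-(5-hydroxy-7-methoxy-2,2-diphenyl-1,3-benzodioxol-4-yl)-2-methoxyprop-2-en-1-one (enaminone) | CO/C(=C\N(C)C)C(=O)c1c(O)cc(OC)c2OC(c3ccccc3)(c3ccccc3)Oc12 | intermediate
8 | 3,7-dimethoxy-5,6-(diphenylmethylenedioxy)-4H-chromen-4-one | COC1=COc2cc(OC)c3OC(c4ccccc4)(c4ccccc4)Oc3c2C1=O | intermediate
9 | 3-benzyloxy-4-methoxyphenylboronic acid | COc1ccc(B(O)O)cc1OCc1ccccc1 | starting material
10 | (2R,3S)-2-(3-benzyloxy-4-methoxyphenyl)-3,7-dimethoxy-5,6-(diphenylmethylenedioxy)chroman-4-one (cis epimer) | COc1ccc([C@H]2Oc3cc(OC)c4OC(c5ccccc5)(c5ccccc5)Oc4c3C(=O)[C@H]2OC)cc1OCc1ccccc1 | intermediate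
11 | (2R,3R)-2-(3-benzyloxy-4-methoxyphenyl)-3,7-dimethoxy-5,6-(diphenylmethylenedioxy)chroman-4-one | COc1ccc([C@H]2Oc3cc(OC)c4OC(c5ccccc5)(c5ccccc5)Oc4c3C(=O)[C@@H]2OC)cc1OCc1ccccc1 | intermediate
12 | (2R,3R)-5,6-dihydroxy-2-(3-hydroxy-4-methoxyphenyl)-3,7-dimethoxychroman-4-one | COc1ccc([C@H]2Oc3cc(OC)c(O)c(O)c3C(=O)[C@@H]2OC)cc1O | target

Total step count: 6. Longest linear sequence: 6 steps (1 → 3 → 4 → 5 → 8 → 11 → 12); compounds 2, 6 and 9 are bought.

Steps most likely to fail

Step 5. The electron-rich, α-substituted chromone may insert too slowly, so that protodeboronation of the boronic acid wins. Facial selectivity may be poor, or hydroxide may open the pyranone and erode C2. The fallback replaces catalytic arylation by ring closure plus resolution; it sets out from 5 and returns at 11. Claisen–Schmidt condensation of 5 with commercial 3-benzyloxy-4-methoxybenzaldehyde (KOH, EtOH, rt) should give the (Z)-α-methoxy-2'-hydroxychalcone F1. Intramolecular oxa-Michael addition of its phenol (NaOAc, EtOH, reflux), favoured by the ortho ketal oxygen that twists the chalcone, should give the racemic trans-3-methoxyflavanone F2. Preparative chromatography on a chiral stationary phase then delivers 11. The mirror-image material can be returned to the racemate by base-mediated ring opening and reclosure.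

Step 2. The Lewis acid may cleave the para methoxyl (through the neighbouring borate) or the aliphatic methoxyl (through a five-membered ketone chelate) instead of, or as well as, the intended one. The fallback introduces the oxygen by oxidation and needs no dealkylation; it sets out from 2 and returns at 4. Acylation of commercial phloroglucinol with 2 (BF3·OEt2, 80 °C) should give 2-methoxy-1-(2,4,6-trihydroxyphenyl)ethan-1-one F3. Methylation of its one non-chelated hydroxyl (Me2SO4, 1 equiv, K2CO3, acetone) should give 1-(2,6-dihydroxy-4-methoxyphenyl)-2-methoxyethan-1-one F4. Elbs persulfate oxidation (K2S2O8, aq NaOH, 0–20 °C) places oxygen para to a phenol, at either of two equivalent positions, as potassium 2,4-dihydroxy-6-methoxy-3-(methoxyacetyl)phenyl sulfate F5. Hydrolysis of this sulfate with warm dilute HCl under argon gives 4.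

Step 6. Hydrogenolysis may go too far (opening of the benzylic C2–O1 bond or reduction of the C4 ketone), or the ketal may be removed incompletely. The fallback is non-reductive and runs in two stages; it sets out from 11 and returns at 12. Hydrolysis of the ketal (AcOH/H2O, 90 °C) should give (2R,3R)-2-(3-benzyloxy-4-methoxyphenyl)-5,6-dihydroxy-3,7-dimethoxychroman-4-one F6. Lewis-acid debenzylation with a cation scavenger (BCl3, pentamethylbenzene, CH2Cl2, −78 °C), which spares aryl methyl ethers, then gives 12.

Further compounds
F1 | step 5 | (Z)-3-(3-benzyloxy-4-methoxyphenyl)-1-(5-hydroxy-7-methoxy-2,2-diphenyl-1,3-benzodioxol-4-yl)-2-methoxyprop-2-en-1-one | CO/C(=C\c1ccc(OC)c(OCc2ccccc2)c1)C(=O)c1c(O)cc(OC)c2OC(c3ccccc3)(c3ccccc3)Oc12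
F2 | step 5 | racemic trans-2-(3-benzyloxy-4-methoxyphenyl)-3,7-dimethoxy-5,6-(diphenylmethylenedioxy)chroman-4-one (equimolar 2R,3R and 2S,3S) | COc1ccc([C@H]2Oc3cc(OC)c4OC(c5ccccc5)(c5ccccc5)Oc4c3C(=O)[C@@H]2OC)cc1OCc1ccccc1.COc1ccc([C@@H]2Oc3cc(OC)c4OC(c5ccccc5)(c5ccccc5)Oc4c3C(=O)[C@H]2OC)cc1OCc1ccccc1
F3 | step 2 | 2-methoxy-1-(2,4,6-trihydroxyphenyl)ethan-1-one | COCC(=O)c1c(O)cc(O)cc1O
F4 | step 2 | 1-(2,6-dihydroxy-4-methoxyphenyl)-2-methoxyethan-1-one | COCC(=O)c1c(O)cc(OC)cc1O
F5 | step 2 | potassium 2,4-dihydroxy-6-methoxy-3-(methoxyacetyl)phenyl sulfate | COCC(=O)c1c(O)cc(OC)c(OS(=O)(=O)[O-])c1O.[K+]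
F6 | step 6 | (2R,3R)-2-(3-benzyloxy-4-methoxyphenyl)-5,6-dihydroxy-3,7-dimethoxychroman-4-one | COc1ccc([C@H]2Oc3cc(OC)c(O)c(O)c3C(=O)[C@@H]2OC)cc1OCc1ccccc1
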